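**Strategy.** The norbornene core (bridgeheads C1 and C3, alkene C4=C5, one-carbon bridge C2 carrying its acetate on the alkene side; guaiane numbering) is traced back to a bicyclo[2.2.2]octenone whose keto bridge is one carbon longer. A methoxide-triggered semibenzilic (quasi-Favorskii) shift of C3 from the carbonyl carbon to the brominated carbon contracts that bridge and leaves C2 as a methyl ester, which is later exchanged for acetate by Baeyer–Villiger oxidation. The α-bromo ketone comes from a Diels–Alder reaction between a dearomatised guaiacol (benzocycloheptane lactone) and the α-methylene lactone of a silyl-protected hydroxy-eudesmanolide, followed by SmI2 demethoxylation and bromination.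

Key step: step 24

Remark (numbering): guaiane numbers C1–C15 are used for the guaianolide half and primed eudesmane numbers for the other half; in the aromatic precursors Ca is the ring carbon bearing OH (later the bridge ketone) and Cb the one bearing OMe (later C2).
Remark (stereochemistry as drawn): the eudesmanolide half is 1'S,4'R,7'S,8'S,10'S (cis lactone, all substituents on the face of the angular methyl) and maps onto (S)-Wieland–Miescher ketone; the guaianolide lactone is trans-fused (7S,8R) with 10R.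
Remark (halo ketone): the brominated carbon keeps one hydrogen, so only cyclopropanone formation is excluded and the bromide can still epimerise by enolisation; the route therefore also relies on the thermodynamic preference of the C2 ester, and keeps C11 as CH2 and C1'–OH silylated until after the contraction.

**Fragment A (phenol 17)**

Step 1
Reactants: 1 2-methoxy-5-methylphenol
Product: 2 2-isopropoxy-1-methoxy-4-methylbenzene
Conditions: 2-bromopropane, K2CO3, DMF, 60 °C
Reagents that add atoms: 2-bromopropane, CC(C)Br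
Why: Williamson etherification; the bulky isopropyl ether leaves the methoxy group as the only effective director for the next lithiation and is removed by AlCl3 in step 8.

Step 2
Reactants: 2 2-isopropoxy-1-methoxy-4-methylbenzene; 3 (S)-β-butyrolactone
Product: 6 (3R)-3-(3-isopropoxy-2-methoxy-5-methylphenyl)butanoic acid, via aryllithium 4 (not isolated), via arylmagnesium bromide 5 (not isolated)
Conditions: n-BuLi, TMEDA, Et2O, 0 °C → rt; MgBr2·OEt2, THF, 0 °C; CuI (10 mol%), 3, −30 → 0 °C; aq. HCl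
Reagents that add atoms: none
Why: Directed ortho-metalation next to OMe (the other ortho position is flanked by isopropoxy and methyl), then copper-catalysed SN2 opening of the β-lactone at its β-carbon with inversion, so the (S)-lactone sets C10 as R.

Step 3
Reactants: 6 (3R)-3-(3-isopropoxy-2-methoxy-5-methylphenyl)butanoic acid
Product: 7 (3R)-3-(3-isopropoxy-2-methoxy-5-methylphenyl)butan-1-ol
Conditions: LiAlH4, THF, 0 °C → rt
Reagents that add atoms: none
Why: Hydride reduction of the carboxylic acid to the primary alcohol; C10 is not involved.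

Step 4
Reactants: 7 (3R)-3-(3-isopropoxy-2-methoxy-5-methylphenyl)butan-1-ol
Product: 8 (3R)-3-(3-isopropoxy-2-methoxy-5-methylphenyl)butanal
Conditions: Dess–Martin periodinane, NaHCO3, CH2Cl2, 0 °C → rt
Reagents that add atoms: none
Why: Dess–Martin oxidation stops at the aldehyde, and the stereocentre is β to the carbonyl and cannot enolise.

Step 5
Reactants: 9 (4S)-4-benzyl-1,3-oxazolidin-2-one; 10 methyl 4-chloro-4-oxobutanoate
Product: 11 methyl 4-[(4S)-4-benzyl-2-oxo-1,3-oxazolidin-3-yl]-4-oxobutanoate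
Conditions: n-BuLi, THF, −78 °C; then 10, −78 → 0 °C
Reagents that add atoms: none
Why: N-acylation of the lithiated oxazolidinone by the acid chloride gives the succinyl imide.

Step 6
Reactants: 8 (3R)-3-(3-isopropoxy-2-methoxy-5-methylphenyl)butanal; 11 succinyl imide
Product: 13 trans-lactone imide (2R,3S lactone; 2R side chain), via syn-aldol hydroxy ester 12 (not isolated)
Conditions: Bu2BOTf, i-Pr2NEt, CH2Cl2, 0 °C; 8, −78 → 0 °C; pH 7 buffer, H2O2, MeOH; then PPTS, PhMe, 60 °C
Reagents that add atoms: none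
Why: Evans syn-aldol reaction: the Z-boron enolate of the imide adds through a closed chair transition state on the face away from the benzyl group, setting C7 and C8 (3S,4R in 12) under reagent control, and acid-catalysed lactonisation of the γ-hydroxy ester then gives the trans-4,5-disubstituted lactone.

Step 7
Reactants: 13 trans-lactone imide
Product: 14 (2R,3S)-2-[(2R)-2-(3-isopropoxy-2-methoxy-5-methylphenyl)propyl]-5-oxotetrahydrofuran-3-carboxylic acid
Conditions: LiOH, H2O2, THF–H2O, 0 °C; Na2SO3; aq. HCl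
Reagents that add atoms: lithium hydroperoxide (from LiOH and H2O2), [Li+].[O-]O
Why: Hydroperoxide attacks the exocyclic imide carbonyl selectively (standard auxiliary cleavage) without epimerising C7, and any opened lactone recloses on acidification.

Step 8
Reactants: 14 lactone acid
Product: 16 phenolic keto lactone (7S,8R,10R; ketone at C6), via acid chloride 15 (not isolated)
Conditions: (COCl)2, DMF (cat.), CH2Cl2, rt; then AlCl3 (3.5 equiv), CH2Cl2, 0 °C → rt
Reagents that add atoms: none
Why: Intramolecular Friedel–Crafts acylation can reach only the free ring position beside the tether, which is para to the oxygen on Ca, so the seven-membered ketone closes there; AlCl3 also dealkylates the secondary isopropyl ether while the methyl ether stays.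

Step 9
Reactants: 16 phenolic keto lactone
Product: 17 phenol lactone (7S,8R,10R), the benzocycloheptane guaiacol
Conditions: Et3SiH, CF3CO2H, CH2Cl2, 0 °C → rt
Reagents that add atoms: none
Why: Ionic hydrogenation reduces the para-hydroxyaryl ketone to CH2 through the oxygen-stabilised benzylic cation; the lactone is inert and C7 is no longer α to a carbonyl afterwards.

**Fragment B (dienophile 34)**

Step 10
Reactants: 18 2-methylcyclohexane-1,3-dione; 19 methyl vinyl ketone
Product: 21 (S)-Wieland–Miescher ketone, via triketone 20 (not isolated)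
Conditions: Et3N (cat.), neat, rt; then L-proline (0.3 equiv), DMSO, rt; recrystallisation
Reagents that add atoms: none
Why: Robinson annulation: Michael addition gives the prochiral triketone and the proline enamine (Hajos–Parrish-type aldol condensation) differentiates the two ring carbonyls to give the (S)-enedione, which recrystallisation should bring to optical purity.

Step 11
Reactants: 21 (S)-Wieland–Miescher ketone
Product: 22 (8aS)-8a-methyl-4-methylidene-3,4,8,8a-tetrahydronaphthalene-1,6(2H,7H)-dione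
Conditions: CH2(OEt)2, POCl3, NaOAc, CHCl3, 65 °C
Reagents that add atoms: diethoxymethane, CCOCOCC
Why: γ-Methylenation of the enone: the extended dienol ether formed in situ is attacked at its γ-carbon C4' by the ethoxymethyl cation and loses ethanol (the vinylogous condensation used for 6-methylenation of steroidal enones), while the saturated ketone beside the quaternary carbon is not engaged.

Step 12
Reactants: 22 4-methylidene enedione
Product: 23 (4R,8aS)-4,8a-dimethyl-3,4,8,8a-tetrahydronaphthalene-1,6(2H,7H)-dione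
Conditions: H2 (1 atm), RhCl(PPh3)3 (5 mol%), benzene, rt
Reagents that add atoms: none
Why: Homogeneous hydrogenation reduces only the exocyclic 1,1-disubstituted alkene and delivers hydrogen to the face away from the 1,3-related angular methyl, so the new C4' methyl is cis to it (4'R); the neutral medium avoids epimerisation through the dienol.

Step 13
Reactants: 23 4,8a-dimethyl enedione
Product: 24 (4aS,5S,8R)-5-hydroxy-4a,8-dimethyl-4,4a,5,6,7,8-hexahydronaphthalen-2(3H)-one
Conditions: NaBH4, EtOH, −10 °C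
Reagents that add atoms: none
Why: Borohydride reduces the saturated ketone in preference to the enone and attacks anti to the angular methyl, giving the equatorial alcohol cis to that methyl (1'S).

Step 14
Reactants: 24 hydroxy enone
Product: 25 (4aS,5S,8R)-5-[(tert-butyldimethylsilyl)oxy]-4a,8-dimethyl-4,4a,5,6,7,8-hexahydronaphthalen-2(3H)-one
Conditions: TBSCl, imidazole, DMAP (cat.), DMF, 45 °C
Reagents that add atoms: tert-butyldimethylsilyl chloride, CC(C)(C)[Si](C)(C)Cl
Why: Silylation protects C1'–OH against the triflation, acylation and organometallic steps ahead.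

Step 15
Reactants: 25 silyloxy enone
Product: 26 cross-conjugated dienyl triflate (C7'–OTf, C7'=C8', C5'=C6')
Conditions: LiN(i-Pr)2, THF, −78 °C; PhNTf2, −78 → 0 °C
Reagents that add atoms: N-phenylbis(trifluoromethanesulfonimide), O=S(=O)(N(c1ccccc1)S(=O)(=O)C(F)(F)F)C(F)(F)F
Why: Kinetic deprotonation at the α'-CH2 (C8') and O-triflation give the enol triflate; the low temperature avoids γ-deprotonation at C4' and so keeps that centre.

Step 16
Reactants: 26 dienyl triflate
Product: 27 ethyl 2-[(4aS,5S,8R)-5-[(tert-butyldimethylsilyl)oxy]-4a,8-dimethyl-4,4a,5,6,7,8-hexahydronaphthalen-2-yl]acetate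
Conditions: BrZnCH2CO2Et (commercial THF solution), Pd(PPh3)4 (5 mol%), THF, 60 °C
Reagents that add atoms: (2-ethoxy-2-oxoethyl)zinc bromide, CCOC(=O)C[Zn]Br
Why: Negishi coupling of the Reformatsky reagent with the alkenyl triflate attaches C11'–C12' to C7' under neutral conditions that leave the skipped ester out of conjugation.

Step 17
Reactants: 27 diene ester
Product: 28 ethyl 2-[(2R,3R,4aS,5S,8R)-5-[(tert-butyldimethylsilyl)oxy]-3-hydroxy-4a,8-dimethyl-2,3,4,4a,5,6,7,8-octahydronaphthalen-2-yl]acetate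
Conditions: 9-BBN, THF, 60 °C; then NaBO3·4H2O, H2O, rt
Reagents that add atoms: sodium perborate, [Na+].[O-]OB=O
Why: Hydroboration–oxidation: boron adds to C8', the less substituted and less hindered diene terminus, from the face opposite the angular methyl with syn delivery of hydrogen to C7', so the side chain ends cis to the angular methyl and C8'–OH trans to it; the C5'=C6' bond flanked by C4' and C10' is left.

Step 18
Reactants: 28 trans hydroxy ester
Product: 29 ethyl 2-[(2R,4aS,5S,8R)-5-[(tert-butyldimethylsilyl)oxy]-4a,8-dimethyl-3-oxo-2,3,4,4a,5,6,7,8-octahydronaphthalen-2-yl]acetate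
Conditions: Dess–Martin periodinane, NaHCO3, CH2Cl2, 0 °C
Reagents that add atoms: none
Why: Buffered Dess–Martin oxidation gives the β,γ-unsaturated ketone without moving the alkene into conjugation or epimerising C7'.

Step 19
Reactants: 29 keto ester
Product: 31 cis-fused lactone (1'S,4'R,7'R,8'S,10'S)-1'-silyloxy-13'-noreudesm-5'-en-8',12'-olide, via cis-hydroxy ester 30 (not isolated)
Conditions: NaBH4, MeOH, −40 → 0 °C; then PPTS (cat.), PhMe, 50 °C
Reagents that add atoms: none
Why: Hydride attacks C8' from the face opposite the axial angular methyl and gives the axial alcohol cis to the side chain, and this cis γ-hydroxy ester lactonises to the cis-fused lactone.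

Step 20
Reactants: 31 cis-fused lactone
Product: 34 (1'S,4'R,7'S,8'S,10'S)-1'-[(tert-butyldimethylsilyl)oxy]eudesma-5',11'(13')-dien-8',12'-olide, via Mannich base 32 (not isolated), via ammonium iodide 33 (not isolated)
Conditions: LiN(i-Pr)2, THF, −78 °C; CH2=NMe2+ I−, −78 °C → rt; MeI, MeOH, rt; aq. NaHCO3, CH2Cl2
Reagents that add atoms: N,N-dimethylmethyleneiminium iodide, C=[N+](C)C.[I-]
Why: α-Methylenation by Mannich reaction of the lactone enolate, quaternisation and Hofmann-type elimination.

**Union, key step and end game**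

Step 21
Reactants: 17 phenol lactone; 34 silyloxy methylene lactone
Product: 36 Diels–Alder adduct (bicyclo[2.2.2]octenone dimethyl ketal), via masked o-benzoquinone 35 (not isolated)
Conditions: PhI(OAc)2, MeOH, 0 °C; evaporation; then 34 (1.0 equiv), PhMe, 90 °C
Reagents that add atoms: methanol, CO
Why: Oxidative dearomatisation gives the o-quinone monoketal, whose tetrasubstituted C1=C5 bond should slow self-dimerisation; its Diels–Alder reaction with the methylene lactone should follow the usual ortho orientation (C11' to C3 beside the dienone carbonyl, C13' to C1), with the lactone carbonyl endo, on the diene face opposite the pseudoaxial C10 methyl and on the convex H7' face of the dienophile, which sets C1, C3 and C11'.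

Step 22
Reactants: 36 Diels–Alder adduct
Product: 37 bicyclo[2.2.2]octenone (Cb now CH2)
Conditions: SmI2 (6 equiv), THF–MeOH, −78 → 0 °C
Reagents that add atoms: none
Why: Two rounds of ketyl formation, β-elimination of methoxide and protonation (reductive cleavage of an α-alkoxy ketone) remove both methoxy groups; lactones, silyl ether and isolated alkenes are inert to SmI2 here.

Step 23
Reactants: 37 bicyclo[2.2.2]octenone
Product: 39 α-bromo ketone (bromine on Cb, syn to C4=C5), via silyl enol ether 38 (not isolated)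
Conditions: LiN(SiMe3)2, THF, −78 °C; Me3SiCl; then NBS, THF, −78 °C
Reagents that add atoms: N-bromosuccinimide, O=C1CCC(=O)N1Br
Why: Only Cb can be deprotonated (an enolate toward bridgehead C3 would be an anti-Bredt alkene and the lactone CH2 is far less acidic), and NBS brominates the enol silane from the C4=C5 side, the other side being screened by C13'H2 and the spiro lactone, which places bromine syn to C4=C5.

Step 24
Reactants: 39 α-bromo ketone
Product: 40 norbornene methyl ester (CO2Me on C2, syn to C4=C5)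
Conditions: NaOMe (5 equiv), MeOH–THF, 0 °C → 40 °C; AcOH; then PPTS, PhMe, 50 °C
Reagents that add atoms: sodium methoxide, [Na+].[O-]C
Why: Methoxide adds reversibly to the bridge ketone, and in the resulting alkoxide the C3–C(O) bond migrates to the bromine-bearing carbon as bromide leaves (semibenzilic, quasi-Favorskii 1,2-shift), so the two-carbon keto bridge becomes the one-carbon bridge C2 with the former carbonyl carbon as an exocyclic methyl ester. The closest known reaction type is the base- or silver-induced ring contraction of bridged, non-enolisable α-halo ketones to the carboxylic acid derivative of the next smaller ring. The five-membered ring C1–C2–C3–C4=C5 is closed not by cyclisation of a chain but by this 1,2-alkyl shift with backside displacement at C2. The C2 stereocentre is controlled by inversion at the C–Br carbon (bromide on the alkene side gives ester on the alkene side) and a second time by thermodynamics: C2–H is enolisable under methoxide and the ester prefers the alkene side because the exo C7' substituent of the saturated bridge crowds the other side, so an epimerised bromide should still converge on 40. The step needs the shift to win over cyclopropanone formation, direct substitution and epoxy-ether formation: bridgehead C3 cannot enolise, C2 is neopentyl-like beside the quaternary C1, and the tetrahedral adduct forms reversibly and can drain through the irreversible shift. Lactones opened by methoxide are reclosed in the acidic finish.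

Step 25
Reactants: 40 norbornene methyl ester
Product: 43 α-methylene lactone methyl ester, via Mannich base 41 (not isolated), via ammonium iodide 42 (not isolated)
Conditions: LiN(i-Pr)2 (1.2 equiv), THF, −78 °C; CH2=NMe2+ I−, −78 °C → rt; MeI, MeOH, rt; aq. NaHCO3, CH2Cl2
Reagents that add atoms: N,N-dimethylmethyleneiminium iodide, C=[N+](C)C.[I-]
Why: Mannich methylenation at C11, the only accessible acidic site: the spiro lactone has no α-hydrogen, and C2–H lies under the C7' substituent and would give a strained exocyclic enolate at the one-carbon bridge.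

Step 26
Reactants: 43 α-methylene lactone methyl ester
Product: 44 C2 carboxylic acid
Conditions: Me3SnOH (6 equiv), ClCH2CH2Cl, 80 °C; then 0.1 M HCl
Reagents that add atoms: trimethyltin hydroxide, C[Sn](C)(C)O
Why: Tin-hydroxide-mediated ester hydrolysis cleaves hindered methyl esters under near-neutral conditions without conjugate addition to the methylene lactone, and any opened lactone recloses on acidification.

Step 27
Reactants: 44 C2 carboxylic acid
Product: 46 C2 methyl ketone, via acid chloride 45 (not isolated)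
Conditions: 1-chloro-N,N,2-trimethylpropenylamine, CH2Cl2, 0 °C; then MeZnCl, Pd(PPh3)4 (5 mol%), THF, 0 °C → rt
Reagents that add atoms: methylzinc chloride, C[Zn]Cl
Why: Neutral acid chloride formation followed by palladium-catalysed acylation of the organozinc reagent (Negishi acylation) gives the ketone, since organozincs do not add to lactones or to the methylene lactone.

Step 28
Reactants: 46 C2 methyl ketone
Product: 47 C2 acetate (1'-silyl ether of the target)
Conditions: Me3SiOOSiMe3 (2 equiv), Me3SiOTf (10 mol%), CH2Cl2, −78 → −30 °C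
Reagents that add atoms: bis(trimethylsilyl) peroxide, C[Si](C)(C)OO[Si](C)(C)C
Why: Baeyer–Villiger oxidation with a silyl peroxide, which adds to the activated carbonyl but is not an epoxidising agent for C4=C5, C5'=C6' or the methylene lactone; the secondary C2 migrates in preference to methyl with retention, so the acetate stays syn to C4=C5.

Step 29
Reactants: 47 C2 acetate silyl ether
Product: 48 target
Conditions: HF·pyridine, pyridine, THF, 0 °C → rt
Reagents that add atoms: none
Why: Buffered fluoride cleaves the hindered secondary silyl ether; the acetate and the methylene lactone tolerate these conditions.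

**Compound list**

1 | 2-methoxy-5-methylphenol | Cc1ccc(OC)c(O)c1 | starting material
2 | 2-isopropoxy-1-methoxy-4-methylbenzene | Cc1ccc(OC)c(OC(C)C)c1 | intermediate
3 | (S)-β-butyrolactone, (4S)-4-methyloxetan-2-one | C[C@H]1CC(=O)O1 | starting material
4 | (3-isopropoxy-2-methoxy-5-methylphenyl)lithium | [Li]c1cc(C)cc(OC(C)C)c1OC | intermediate
5 | (3-isopropoxy-2-methoxy-5-methylphenyl)magnesium bromide | Br[Mg]c1cc(C)cc(OC(C)C)c1OC | intermediate
6 | (3R)-3-(3-isopropoxy-2-methoxy-5-methylphenyl)butanoic acid | C[C@H](CC(=O)O)c1cc(C)cc(OC(C)C)c1OC | intermediate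
7 | (3R)-3-(3-isopropoxy-2-methoxy-5-methylphenyl)butan-1-ol | C[C@H](CCO)c1cc(C)cc(OC(C)C)c1OC | intermediate
8 | (3R)-3-(3-isopropoxy-2-methoxy-5-methylphenyl)butanal | C[C@H](CC=O)c1cc(C)cc(OC(C)C)c1OC | intermediate
9 | (4S)-4-benzyl-1,3-oxazolidin-2-one | O=C1N[C@@H](Cc2ccccc2)CO1 | starting material
10 | methyl 4-chloro-4-oxobutanoate | COC(=O)CCC(Cl)=O | starting material
11 | methyl 4-[(4S)-4-benzyl-2-oxo-1,3-oxazolidin-3-yl]-4-oxobutanoate | COC(=O)CCC(=O)N1[C@@H](Cc2ccccc2)COC1=O | intermediate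
12 | methyl (3S,4R,6R)-3-{[(4S)-4-benzyl-2-oxo-1,3-oxazolidin-3-yl]carbonyl}-4-hydroxy-6-(3-isopropoxy-2-methoxy-5-methylphenyl)heptanoate | COC(=O)C[C@H](C(=O)N1[C@@H](Cc2ccccc2)COC1=O)[C@H](O)C[C@@H](C)c1cc(C)cc(OC(C)C)c1OC | intermediate
13 | (4S)-4-benzyl-3-({(2R,3S)-2-[(2R)-2-(3-isopropoxy-2-methoxy-5-methylphenyl)propyl]-5-oxotetrahydrofuran-3-yl}carbonyl)-1,3-oxazolidin-2-one | O=C1C[C@H](C(=O)N2[C@@H](Cc3ccccc3)COC2=O)[C@@H](C[C@@H](C)c4cc(C)cc(OC(C)C)c4OC)O1 | intermediate
14 | (2R,3S)-2-[(2R)-2-(3-isopropoxy-2-methoxy-5-methylphenyl)propyl]-5-oxotetrahydrofuran-3-carboxylic acid | O=C1C[C@H](C(=O)O)[C@@H](C[C@@H](C)c2cc(C)cc(OC(C)C)c2OC)O1 | intermediate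
15 | acid chloride of 14 | O=C1C[C@H](C(Cl)=O)[C@@H](C[C@@H](C)c2cc(C)cc(OC(C)C)c2OC)O1 | intermediate
16 | phenolic keto lactone (7S,8R,10R): benzo-fused seven-membered ring C1–C10–C9–C8–C7–C6(=O)–C5, trans 8,12-lactone with C11H2, OH on Ca, OMe on Cb, methyl on C4 | C1C(=O)O[C@@H]2C[C@@H](C)c3c(OC)c(O)cc(C)c3C(=O)[C@@H]12 | intermediate
17 | phenol lactone (7S,8R,10R), as 16 with C6 as CH2 | C1C(=O)O[C@@H]2C[C@@H](C)c3c(OC)c(O)cc(C)c3C[C@@H]12 | intermediate
18 | 2-methylcyclohexane-1,3-dione | CC1C(=O)CCCC1=O | starting material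
19 | methyl vinyl ketone | CC(=O)C=C | starting material
20 | 2-methyl-2-(3-oxobutyl)cyclohexane-1,3-dione | CC(=O)CCC1(C)C(=O)CCCC1=O | intermediate
21 | (S)-Wieland–Miescher ketone, (8aS)-8a-methyl-3,4,8,8a-tetrahydronaphthalene-1,6(2H,7H)-dione | O=C1CC[C@@]2(C)C(=C1)CCCC2=O | intermediate
22 | (8aS)-8a-methyl-4-methylidene-3,4,8,8a-tetrahydronaphthalene-1,6(2H,7H)-dione | O=C1CC[C@@]2(C)C(=C1)C(=C)CCC2=O | intermediate
23 | (4R,8aS)-4,8a-dimethyl-3,4,8,8a-tetrahydronaphthalene-1,6(2H,7H)-dione | O=C1CC[C@@]2(C)C(=C1)[C@H](C)CCC2=O | intermediate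
24 | (4aS,5S,8R)-5-hydroxy-4a,8-dimethyl-4,4a,5,6,7,8-hexahydronaphthalen-2(3H)-one | O=C1CC[C@@]2(C)C(=C1)[C@H](C)CC[C@@H]2O | intermediate
25 | (4aS,5S,8R)-5-[(tert-butyldimethylsilyl)oxy]-4a,8-dimethyl-4,4a,5,6,7,8-hexahydronaphthalen-2(3H)-one | O=C1CC[C@@]2(C)C(=C1)[C@H](C)CC[C@@H]2O[Si](C)(C)C(C)(C)C | intermediate
26 | (4aS,5S,8R)-5-[(tert-butyldimethylsilyl)oxy]-4a,8-dimethyl-4,4a,5,6,7,8-hexahydronaphthalen-2-yl trifluoromethanesulfonate | O=S(=O)(OC1=CC[C@@]2(C)C(=C1)[C@H](C)CC[C@@H]2O[Si](C)(C)C(C)(C)C)C(F)(F)F | intermediate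
27 | ethyl 2-[(4aS,5S,8R)-5-[(tert-butyldimethylsilyl)oxy]-4a,8-dimethyl-4,4a,5,6,7,8-hexahydronaphthalen-2-yl]acetate | CCOC(=O)CC1=CC[C@@]2(C)C(=C1)[C@H](C)CC[C@@H]2O[Si](C)(C)C(C)(C)C | intermediate
28 | ethyl 2-[(2R,3R,4aS,5S,8R)-5-[(tert-butyldimethylsilyl)oxy]-3-hydroxy-4a,8-dimethyl-2,3,4,4a,5,6,7,8-octahydronaphthalen-2-yl]acetate | CCOC(=O)C[C@@H]1C=C2[C@H](C)CC[C@H](O[Si](C)(C)C(C)(C)C)[C@@]2(C)C[C@H]1O | intermediate
29 | ethyl 2-[(2R,4aS,5S,8R)-5-[(tert-butyldimethylsilyl)oxy]-4a,8-dimethyl-3-oxo-2,3,4,4a,5,6,7,8-octahydronaphthalen-2-yl]acetate | CCOC(=O)C[C@@H]1C=C2[C@H](C)CC[C@H](O[Si](C)(C)C(C)(C)C)[C@@]2(C)CC1=O | intermediate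
30 | (2R,3S,4aS,5S,8R) epimer of 28 (C8'–OH cis to the side chain) | CCOC(=O)C[C@@H]1C=C2[C@H](C)CC[C@H](O[Si](C)(C)C(C)(C)C)[C@@]2(C)C[C@@H]1O | intermediate
31 | (1'S,4'R,7'R,8'S,10'S)-1'-[(tert-butyldimethylsilyl)oxy]-13'-noreudesm-5'-en-8',12'-olide (cis lactone) | C1C(=O)O[C@H]2C[C@@]3(C)C(=C[C@@H]12)[C@H](C)CC[C@@H]3O[Si](C)(C)C(C)(C)C | intermediate
32 | 11'-(dimethylaminomethyl) derivative of 31 (C11' undefined) | CN(C)CC1C(=O)O[C@H]2C[C@@]3(C)C(=C[C@@H]12)[C@H](C)CC[C@@H]3O[Si](C)(C)C(C)(C)C | intermediate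
33 | trimethylammonium iodide of 32 | C[N+](C)(C)CC1C(=O)O[C@H]2C[C@@]3(C)C(=C[C@@H]12)[C@H](C)CC[C@@H]3O[Si](C)(C)C(C)(C)C.[I-] | intermediate
34 | (1'S,4'R,7'S,8'S,10'S)-1'-[(tert-butyldimethylsilyl)oxy]eudesma-5',11'(13')-dien-8',12'-olide | C=C1C(=O)O[C@H]2C[C@@]3(C)C(=C[C@@H]12)[C@H](C)CC[C@@H]3O[Si](C)(C)C(C)(C)C | intermediate
35 | masked o-benzoquinone: 6,6-dimethoxycyclohexa-2,4-dienone from 17 (C=O at Ca, ketal at Cb, diene C3=C4–C5=C1) | C1C(=O)O[C@@H]2C[C@@H](C)C3=C(C[C@@H]12)C(C)=CC(=O)C3(OC)OC | intermediate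
36 | Diels–Alder adduct: bicyclo[2.2.2]octenone (bridgeheads C1, C3; C4=C5; Ca=O on C3; Cb(OMe)2 on C1; C13'H2 on C1 anti to the C10 methyl; spiro C11' on C3 with C12'=O on the C4=C5 side and C7' on the keto-bridge side) | C1C(=O)O[C@@H]2C[C@@H](C)[C@]34C[C@]5(C(=O)O[C@H]6C[C@@]7(C)C(=C[C@H]65)[C@H](C)CC[C@@H]7O[Si](C)(C)C(C)(C)C)[C@H](C(C)=C3C[C@@H]12)C(=O)C4(OC)OC | intermediate
37 | as 36 with Cb as CH2 | C1C(=O)O[C@@H]2C[C@@H](C)[C@]34C[C@]5(C(=O)O[C@H]6C[C@@]7(C)C(=C[C@H]65)[C@H](C)CC[C@@H]7O[Si](C)(C)C(C)(C)C)[C@H](C(C)=C3C[C@@H]12)C(=O)C4 | intermediate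
38 | trimethylsilyl enol ether of 37 (Ca(OSiMe3)=Cb) | C1C(=O)O[C@@H]2C[C@@H](C)[C@]34C[C@]5(C(=O)O[C@H]6C[C@@]7(C)C(=C[C@H]65)[C@H](C)CC[C@@H]7O[Si](C)(C)C(C)(C)C)[C@H](C(C)=C3C[C@@H]12)C(O[Si](C)(C)C)=C4 | intermediate
39 | α-bromo bicyclo[2.2.2]octenone (Br on Cb, syn to C4=C5) | C1C(=O)O[C@@H]2C[C@@H](C)[C@]34C[C@]5(C(=O)O[C@H]6C[C@@]7(C)C(=C[C@H]65)[C@H](C)CC[C@@H]7O[Si](C)(C)C(C)(C)C)[C@H](C(C)=C3C[C@@H]12)C(=O)[C@@H]4Br | intermediate
40 | norbornene with C2 methyl ester syn to C4=C5 | C1C(=O)O[C@@H]2C[C@@H](C)[C@]34C[C@]5(C(=O)O[C@H]6C[C@@]7(C)C(=C[C@H]65)[C@H](C)CC[C@@H]7O[Si](C)(C)C(C)(C)C)[C@H](C(C)=C3C[C@@H]12)[C@@H]4C(=O)OC | intermediate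
41 | 11-(dimethylaminomethyl) derivative of 40 (C11 undefined) | CN(C)CC1C(=O)O[C@@H]2C[C@@H](C)[C@]34C[C@]5(C(=O)O[C@H]6C[C@@]7(C)C(=C[C@H]65)[C@H](C)CC[C@@H]7O[Si](C)(C)C(C)(C)C)[C@H](C(C)=C3C[C@@H]12)[C@@H]4C(=O)OC | intermediate
42 | trimethylammonium iodide of 41 | C[N+](C)(C)CC1C(=O)O[C@@H]2C[C@@H](C)[C@]34C[C@]5(C(=O)O[C@H]6C[C@@]7(C)C(=C[C@H]65)[C@H](C)CC[C@@H]7O[Si](C)(C)C(C)(C)C)[C@H](C(C)=C3C[C@@H]12)[C@@H]4C(=O)OC.[I-] | intermediate
43 | as 40 with C11=C13H2 | C=C1C(=O)O[C@@H]2C[C@@H](C)[C@]34C[C@]5(C(=O)O[C@H]6C[C@@]7(C)C(=C[C@H]65)[C@H](C)CC[C@@H]7O[Si](C)(C)C(C)(C)C)[C@H](C(C)=C3C[C@@H]12)[C@@H]4C(=O)OC | intermediate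
44 | C2 carboxylic acid (syn to C4=C5) | C=C1C(=O)O[C@@H]2C[C@@H](C)[C@]34C[C@]5(C(=O)O[C@H]6C[C@@]7(C)C(=C[C@H]65)[C@H](C)CC[C@@H]7O[Si](C)(C)C(C)(C)C)[C@H](C(C)=C3C[C@@H]12)[C@@H]4C(=O)O | intermediate
45 | C2 acid chloride | C=C1C(=O)O[C@@H]2C[C@@H](C)[C@]34C[C@]5(C(=O)O[C@H]6C[C@@]7(C)C(=C[C@H]65)[C@H](C)CC[C@@H]7O[Si](C)(C)C(C)(C)C)[C@H](C(C)=C3C[C@@H]12)[C@@H]4C(=O)Cl | intermediate
46 | C2 methyl ketone (acetyl syn to C4=C5) | C=C1C(=O)O[C@@H]2C[C@@H](C)[C@]34C[C@]5(C(=O)O[C@H]6C[C@@]7(C)C(=C[C@H]65)[C@H](C)CC[C@@H]7O[Si](C)(C)C(C)(C)C)[C@H](C(C)=C3C[C@@H]12)[C@@H]4C(C)=O | intermediate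
47 | 1'-O-(tert-butyldimethylsilyl) derivative of the target | C=C1C(=O)O[C@@H]2C[C@@H](C)[C@]34C[C@]5(C(=O)O[C@H]6C[C@@]7(C)C(=C[C@H]65)[C@H](C)CC[C@@H]7O[Si](C)(C)C(C)(C)C)[C@H](C(C)=C3C[C@@H]12)[C@@H]4OC(C)=O | intermediate
48 | target | C=C1C(=O)O[C@@H]2C[C@@H](C)[C@]34C[C@]5(C(=O)O[C@H]6C[C@@]7(C)C(=C[C@H]65)[C@H](C)CC[C@@H]7O)[C@H](C(C)=C3C[C@@H]12)[C@@H]4OC(C)=O | target

**Totals.** Total step count: 29. Longest linear sequence: 20 steps (steps 10–29, from 18 and 19 to 48).

**Steps most likely to fail**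

Step 24. The tetrahedral methoxide adduct may close to an epoxy ether, or the bromide may simply be solvolysed, so that no ring contraction takes place. The fallback is a photochemical Wolff ring contraction that sets out from ketone 37 and comes back at ester 40. Ketone 37 would be C-trifluoroacetylated at Cb (LiN(SiMe3)2, CF3CO2CH2CF3, THF, −78 °C) to the trifluoroacetyl ketone F1. Diazo transfer with methanesulfonyl azide and Et3N would then give the α-diazo ketone F2. Irradiation of F2 in methanol (Pyrex filter, 0 °C) would lead through the ring-contracted ketene to ester 40 together with its C2 epimer F3, and NaOMe in MeOH would equilibrate F3 to 40.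

Step 21. The dienone may dimerise, rearomatise or decompose before the hindered dienophile intercepts it, or add with poor facial selectivity. The fallback changes the diene; it sets out from phenol 17 and comes back at ketone 37. Wessely acetoxylation of 17 with Pb(OAc)4 in AcOH would give the more robust 6-acetoxy-6-methoxy dienone F4, which can be purified and heated with 34 at higher temperature to the adduct F5. SmI2 in THF–MeOH would remove both the acetoxy and the methoxy group of F5 and give 37.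

Step 28. Oxygen transfer to the C4=C5 alkene, or slow migration of the strained bridge carbon C2, may outrun the Criegee rearrangement. The fallback is a decarboxylative oxygenation that sets out from acid 44 and comes back at acetate 47. Acid 44 would be converted with N-hydroxypyridine-2-thione and DCC into the Barton ester F6. Photolysis of F6 under O2 with tert-butyl thiol should give the hydroperoxide F7, because oxygen reaches the C2 radical from the open alkene side and not from under C7'. Triethyl phosphite would reduce F7 to the alcohol F8, and Ac2O with DMAP would give 47.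

**Further compounds**

F1 | step 24 | Cb-trifluoroacetyl derivative of ketone 37 | C1C(=O)O[C@@H]2C[C@@H](C)[C@]34C[C@]5(C(=O)O[C@H]6C[C@@]7(C)C(=C[C@H]65)[C@H](C)CC[C@@H]7O[Si](C)(C)C(C)(C)C)[C@H](C(C)=C3C[C@@H]12)C(=O)C4C(=O)C(F)(F)F
F2 | step 24 | α-diazo ketone (diazo on Cb) | C1C(=O)O[C@@H]2C[C@@H](C)[C@]34C[C@]5(C(=O)O[C@H]6C[C@@]7(C)C(=C[C@H]65)[C@H](C)CC[C@@H]7O[Si](C)(C)C(C)(C)C)[C@H](C(C)=C3C[C@@H]12)C(=O)C4=[N+]=[N-]
F3 | step 24 | C2 epimer of ester 40 (ester anti to C4=C5) | C1C(=O)O[C@@H]2C[C@@H](C)[C@]34C[C@]5(C(=O)O[C@H]6C[C@@]7(C)C(=C[C@H]65)[C@H](C)CC[C@@H]7O[Si](C)(C)C(C)(C)C)[C@H](C(C)=C3C[C@@H]12)[C@H]4C(=O)OC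
F4 | step 21 | 6-acetoxy-6-methoxycyclohexa-2,4-dienone from 17 (Cb undefined) | C1C(=O)O[C@@H]2C[C@@H](C)C3=C(C[C@@H]12)C(C)=CC(=O)C3(OC)OC(C)=O
F5 | step 21 | Diels–Alder adduct with acetoxy and methoxy on Cb | C1C(=O)O[C@@H]2C[C@@H](C)[C@]34C[C@]5(C(=O)O[C@H]6C[C@@]7(C)C(=C[C@H]65)[C@H](C)CC[C@@H]7O[Si](C)(C)C(C)(C)C)[C@H](C(C)=C3C[C@@H]12)C(=O)C4(OC)OC(C)=O
F6 | step 28 | Barton ester of acid 44 | C=C1C(=O)O[C@@H]2C[C@@H](C)[C@]34C[C@]5(C(=O)O[C@H]6C[C@@]7(C)C(=C[C@H]65)[C@H](C)CC[C@@H]7O[Si](C)(C)C(C)(C)C)[C@H](C(C)=C3C[C@@H]12)[C@@H]4C(=O)On1ccccc1=S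
F7 | step 28 | C2 hydroperoxide (syn to C4=C5) | C=C1C(=O)O[C@@H]2C[C@@H](C)[C@]34C[C@]5(C(=O)O[C@H]6C[C@@]7(C)C(=C[C@H]65)[C@H](C)CC[C@@H]7O[Si](C)(C)C(C)(C)C)[C@H](C(C)=C3C[C@@H]12)[C@@H]4OO
F8 | step 28 | C2 alcohol (syn to C4=C5) | C=C1C(=O)O[C@@H]2C[C@@H](C)[C@]34C[C@]5(C(=O)O[C@H]6C[C@@]7(C)C(=C[C@H]65)[C@H](C)CC[C@@H]7O[Si](C)(C)C(C)(C)C)[C@H](C(C)=C3C[C@@H]12)[C@@H]4O
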